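**Retrosynthetic overview**

1. Atom labels: C1 is the carbinol carbon on ring A (3,4-dimethoxyphenyl), C2 the neighbouring stereocentre, C3 the allylic CH2, C4=C5 the alkene, ring B the 4-methoxyphenyl ring. The ester C–O bond is cut first, giving the C1–C5 diol and O-silylated (Z)-2-(hydroxymethyl)but-2-enoic acid, which is made from (E)-but-2-enal by α-iodination, reduction, silylation and carbonylation with retention.
2. C4=C5 is cut by a Wittig disconnection into a lactol and the ylide of (4-methoxybenzyl)triphenylphosphonium chloride; the lactol comes from a trans γ-lactone acid by two reductions.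
3. Key disconnection: the lactone C1–O bond. The route rests on C1 being the only benzylic carbon of ring A and lying para to its 4-methoxy group, while O–C1–C2–C3–C4 is a γ-lactone once C4 is a carboxyl carbon; anodic oxidation of the 4-arylbutanoic acid therefore closes the ring at C1.
4. The acid precursor comes from Stobbe condensation of 3,4-dimethoxybenzaldehyde with di-tert-butyl succinate and asymmetric hydrogenation, which sets C2. The C2 carboxyl stays a tert-butyl ester through the oxidation, because a free carboxyl three atoms from ring A could add to the ipso carbon of the radical cation.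
5. Ring order: one ring only is built, the oxolan-2-one in step 3; it is reduced to the lactol in step 6 and opened in step 7, with C1 and C2 keeping their configuration.

Key step: step 3

Assumption: the sense of induction in step 2 is assigned by analogy with alkylidenesuccinate half-esters, for which (S,S)-Et-DuPhos on monovalent rhodium is expected to give the (R) acid; the (R,R) ligand is equally available if the analogy does not hold.

**Route**

Step 1
Reactants: 1 3,4-dimethoxybenzaldehyde; 2 di-tert-butyl butanedioate
Product: 3 (3E)-3-(tert-butoxycarbonyl)-4-(3,4-dimethoxyphenyl)but-3-enoic acid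
Conditions: KOtBu (1.2 equiv), t-BuOH, reflux; then aq. HCl
Reagents that add atoms: none
Why: Stobbe condensation, in which the succinate enolate adds to the aldehyde, the aldolate lactonises onto the distal ester and base-induced E1cB ring opening gives the E half-ester with the free carboxyl on the CH2 arm and the tert-butyl ester on the alkene carbon.

Step 2
Reactants: 3 (3E)-3-(tert-butoxycarbonyl)-4-(3,4-dimethoxyphenyl)but-3-enoic acid
Product: 4 (3R)-3-(tert-butoxycarbonyl)-4-(3,4-dimethoxyphenyl)butanoic acid
Conditions: H2 (5 bar), [Rh(cod)2]BF4 (0.5 mol %), (S,S)-Et-DuPhos (0.55 mol %), NaOMe (10 mol %), MeOH, rt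
Reagents that add atoms: none
Why: Rhodium-catalysed asymmetric hydrogenation of an itaconate-type half-ester as its carboxylate, which chelates monovalent rhodium through the alkene and the CH2CO2 arm so that the C2-symmetric bisphospholane delivers hydrogen to one alkene face and sets the R centre (C2 of the target).

Step 3
Reactants: 4 (3R)-3-(tert-butoxycarbonyl)-4-(3,4-dimethoxyphenyl)butanoic acid
Product: 5 tert-butyl (2S,3S)-2-(3,4-dimethoxyphenyl)-5-oxooxolane-3-carboxylate (trans)
Conditions: graphite anode, platinum cathode, undivided cell, constant current (5 mA cm−2, 2.2 F mol−1), 2,4,6-collidine (2 equiv), n-Bu4NBF4 (0.1 M), MeCN/(CF3)2CHOH 9:1, rt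
Reagents that add atoms: none
Why: Ring A gives up one electron at the anode, collidine removes the benzylic proton of the radical cation, and a second electron transfer gives the benzylic cation, a para-quinone-methide oxocarbenium ion stabilised by the 4-methoxy group. The CH2CO2H carboxylate adds to it in a 5-exo-trig closure that forms the C–O bond and the oxolanone ring. The new benzylic stereocentre is controlled by the existing centre next to it: in the envelope transition state the aryl group and the bulky tert-butoxycarbonyl group stay apart, so the trans (2S,3S) lactone is expected, and reversible ionisation of the benzylic C–O bond under acid can correct any cis isomer toward trans. The closest known reaction type is the oxidative benzylic C–H lactonisation of 4-arylbutanoic acids with electron-rich rings, run anodically or with DDQ. The step needs site selectivity (ring A has a single benzylic carbon), closure at the benzylic carbon in preference to carboxylate attack at the ipso carbon (secured by keeping the second carboxyl as its tert-butyl ester, so that the only spiro mode left is six-membered), and protection from over-oxidation (the acyloxy group now on the benzylic carbon raises the oxidation potential, and the charge is limited).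

Step 4
Reactants: 5 tert-butyl (2S,3S)-2-(3,4-dimethoxyphenyl)-5-oxooxolane-3-carboxylate
Product: 6 (2S,3S)-2-(3,4-dimethoxyphenyl)-5-oxooxolane-3-carboxylic acid
Conditions: CF3CO2H/CH2Cl2 (1:4), 0 °C → rt
Reagents that add atoms: none
Why: Acidolysis of the tert-butyl ester (E1 loss of 2-methylpropene) leaves the lactone closed and avoids base, which could open this lactone by β-elimination as in the last stage of a Stobbe reaction, while any cis lactone can equilibrate to trans through reversible benzylic ionisation.

Step 5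
Reactants: 6 (2S,3S)-2-(3,4-dimethoxyphenyl)-5-oxooxolane-3-carboxylic acid
Product: 7 (4R,5S)-5-(3,4-dimethoxyphenyl)-4-(hydroxymethyl)oxolan-2-one
Conditions: BH3·SMe2 (1.5 equiv), THF, 0 °C → rt; then MeOH
Reagents that add atoms: none
Why: Chemoselective borane reduction of the carboxylic acid through its acyloxyborane, which is faster than reduction of the lactone and touches no stereocentre; a possible acyl shift of the lactone to the new primary hydroxyl would be harmless, since both lactones lead to the same hydroxy aldehyde.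

Step 6
Reactants: 7 (4R,5S)-5-(3,4-dimethoxyphenyl)-4-(hydroxymethyl)oxolan-2-one
Product: 8 (4R,5S)-5-(3,4-dimethoxyphenyl)-4-(hydroxymethyl)oxolan-2-ol (mixture of anomers)
Conditions: i-Bu2AlH (2.3 equiv), CH2Cl2, −78 °C; then MeOH, aq. potassium sodium tartrate
Reagents that add atoms: none
Why: Partial reduction of a γ-lactone to the lactol by i-Bu2AlH at low temperature, where the tetrahedral aluminium acetal does not collapse, the first equivalent being consumed by the free hydroxyl.

Step 7
Reactants: 8 (4R,5S)-5-(3,4-dimethoxyphenyl)-4-(hydroxymethyl)oxolan-2-ol; 9 (4-methoxybenzyl)triphenylphosphonium chloride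
Product: 11 (1S,2R)-1-(3,4-dimethoxyphenyl)-2-[3-(4-methoxyphenyl)prop-2-en-1-yl]propane-1,3-diol (E/Z mixture), via (4-methoxybenzylidene)triphenylphosphorane 10 (not isolated)
Conditions: 9 (3.5 equiv), KOtBu (3.4 equiv), THF, 0 °C; then 8, 0 °C → 50 °C
Reagents that add atoms: none
Why: Wittig olefination of the open hydroxy-aldehyde form of the lactol by a semi-stabilised benzylic ylide, used in excess to cover the two hydroxyl groups; an E/Z mixture is expected and is corrected in step 8, and neither stereocentre is α to the aldehyde, so none can epimerise.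

Step 8
Reactants: 11 (1S,2R)-1-(3,4-dimethoxyphenyl)-2-[3-(4-methoxyphenyl)prop-2-en-1-yl]propane-1,3-diol (E/Z mixture)
Product: 12 (1S,2R)-1-(3,4-dimethoxyphenyl)-2-[(2E)-3-(4-methoxyphenyl)prop-2-en-1-yl]propane-1,3-diol
Conditions: PhSSPh (10 mol %), hν (sun lamp), PhH, 40 °C
Reagents that add atoms: none
Why: Thiyl-radical-catalysed alkene isomerisation, in which reversible addition of PhS• to the styrene double bond equilibrates it to the more stable E isomer; it is done before acylation so that the Z enoate of the side chain is never exposed, and iodine catalysis is avoided because the free hydroxyls could undergo iodoetherification.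

Step 9
Reactants: 13 (E)-but-2-enal
Product: 14 (Z)-2-iodobut-2-enal
Conditions: I2, K2CO3, DMAP (20 mol %), THF/H2O 1:1, rt
Reagents that add atoms: iodine, II
Why: α-Iodination of an enal by conjugate addition of DMAP, iodination of the resulting enolate and E1cB loss of DMAP (a Baylis–Hillman-type pathway), which gives the Z iodoenal with the methyl group trans to the formyl group.

Step 10
Reactants: 14 (Z)-2-iodobut-2-enal
Product: 15 (Z)-2-iodobut-2-en-1-ol
Conditions: NaBH4, CeCl3·7H2O, MeOH, 0 °C
Reagents that add atoms: none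
Why: Luche 1,2-reduction of the aldehyde, which leaves the vinyl iodide and its geometry untouched.

Step 11
Reactants: 15 (Z)-2-iodobut-2-en-1-ol
Product: 16 tert-butyl{[(2Z)-2-iodobut-2-en-1-yl]oxy}dimethylsilane
Conditions: t-BuMe2SiCl, imidazole, DMF, rt
Reagents that add atoms: tert-butyldimethylsilyl chloride, CC(C)(C)[Si](C)(C)Cl
Why: Standard imidazole-mediated silylation of a primary allylic alcohol.

Step 12
Reactants: 16 tert-butyl{[(2Z)-2-iodobut-2-en-1-yl]oxy}dimethylsilane
Product: 17 (2Z)-2-{[(tert-butyldimethylsilyl)oxy]methyl}but-2-enoic acid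
Conditions: CO (1 atm), Pd(OAc)2 (5 mol %), PPh3 (10 mol %), KOAc (4 equiv), DMF/H2O, 50 °C; then aq. citric acid
Reagents that add atoms: carbon monoxide, [C-]#[O+]; water, O
Why: Palladium-catalysed hydroxycarbonylation of a vinyl iodide, in which oxidative addition to zerovalent palladium with retention, CO insertion and hydrolysis of the acylpalladium species place the carboxyl where iodine was, cis to the methyl group, which is the Z geometry of the target side chain.

Step 13
Reactants: 12 (1S,2R)-1-(3,4-dimethoxyphenyl)-2-[(2E)-3-(4-methoxyphenyl)prop-2-en-1-yl]propane-1,3-diol; 17 (2Z)-2-{[(tert-butyldimethylsilyl)oxy]methyl}but-2-enoic acid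
Product: 19 (2R,3S)-3-(3,4-dimethoxyphenyl)-3-hydroxy-2-[(2E)-3-(4-methoxyphenyl)prop-2-en-1-yl]propyl (2Z)-2-{[(tert-butyldimethylsilyl)oxy]methyl}but-2-enoate, via mixed anhydride 18 (not isolated)
Conditions: 17, 2,4,6-Cl3C6H2COCl, Et3N, PhMe, rt; then 12, PhMe, 50 °C
Reagents that add atoms: none
Why: Yamaguchi esterification through the mixed anhydride, run without a nucleophilic pyridine catalyst that could add reversibly to the enoate and erode its Z geometry, the primary hydroxyl reacting faster than the hindered secondary benzylic one.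

Step 14
Reactants: 19 (2R,3S)-3-(3,4-dimethoxyphenyl)-3-hydroxy-2-[(2E)-3-(4-methoxyphenyl)prop-2-en-1-yl]propyl (2Z)-2-{[(tert-butyldimethylsilyl)oxy]methyl}but-2-enoate
Product: 20 (2R,3S)-3-(3,4-dimethoxyphenyl)-3-hydroxy-2-[(2E)-3-(4-methoxyphenyl)prop-2-en-1-yl]propyl (2Z)-2-(hydroxymethyl)but-2-enoate (CNP0280662.1)
Conditions: HF·pyridine, pyridine, THF, 0 °C → rt
Reagents that add atoms: none
Why: Fluoride cleavage of a primary silyl ether with pyridine-buffered HF, mild enough to avoid acyl migration to the neighbouring secondary hydroxyl, ionisation of the electron-rich benzylic alcohol and isomerisation of the enoate.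

**Compound list**

1 | 3,4-dimethoxybenzaldehyde | COc1ccc(C=O)cc1OC | starting material
2 | di-tert-butyl butanedioate | CC(C)(C)OC(=O)CCC(=O)OC(C)(C)C | starting material
3 | (3E)-3-(tert-butoxycarbonyl)-4-(3,4-dimethoxyphenyl)but-3-enoic acid | CC(C)(C)OC(=O)/C(=C/c1ccc(OC)c(OC)c1)CC(=O)O | intermediate
4 | (3R)-3-(tert-butoxycarbonyl)-4-(3,4-dimethoxyphenyl)butanoic acid | CC(C)(C)OC(=O)[C@@H](CC(=O)O)Cc1ccc(OC)c(OC)c1 | intermediate
5 | tert-butyl (2S,3S)-2-(3,4-dimethoxyphenyl)-5-oxooxolane-3-carboxylate | CC(C)(C)OC(=O)[C@H]1CC(=O)O[C@@H]1c1ccc(OC)c(OC)c1 | intermediate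
6 | (2S,3S)-2-(3,4-dimethoxyphenyl)-5-oxooxolane-3-carboxylic acid | OC(=O)[C@H]1CC(=O)O[C@@H]1c1ccc(OC)c(OC)c1 | intermediate
7 | (4R,5S)-5-(3,4-dimethoxyphenyl)-4-(hydroxymethyl)oxolan-2-one | OC[C@H]1CC(=O)O[C@@H]1c1ccc(OC)c(OC)c1 | intermediate
8 | (4R,5S)-5-(3,4-dimethoxyphenyl)-4-(hydroxymethyl)oxolan-2-ol, anomer mixture | OC[C@H]1CC(O)O[C@@H]1c1ccc(OC)c(OC)c1 | intermediate
9 | (4-methoxybenzyl)triphenylphosphonium chloride | COc1ccc(C[P+](c2ccccc2)(c2ccccc2)c2ccccc2)cc1.[Cl-] | starting material
10 | (4-methoxybenzylidene)triphenylphosphorane | COc1ccc(C=P(c2ccccc2)(c2ccccc2)c2ccccc2)cc1 | intermediate (not isolated)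
11 | (1S,2R)-1-(3,4-dimethoxyphenyl)-2-[3-(4-methoxyphenyl)prop-2-en-1-yl]propane-1,3-diol, E/Z mixture | OC[C@@H](CC=Cc1ccc(OC)cc1)[C@H](O)c1ccc(OC)c(OC)c1 | intermediate
12 | (1S,2R)-1-(3,4-dimethoxyphenyl)-2-[(2E)-3-(4-methoxyphenyl)prop-2-en-1-yl]propane-1,3-diol | OC[C@@H](C/C=C/c1ccc(OC)cc1)[C@H](O)c1ccc(OC)c(OC)c1 | intermediate
13 | (E)-but-2-enal | C/C=C/C=O | starting material
14 | (Z)-2-iodobut-2-enal | C/C=C(\I)C=O | intermediate
15 | (Z)-2-iodobut-2-en-1-ol | C/C=C(\I)CO | intermediate
16 | tert-butyl{[(2Z)-2-iodobut-2-en-1-yl]oxy}dimethylsilane | C/C=C(\I)CO[Si](C)(C)C(C)(C)C | intermediate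
17 | (2Z)-2-{[(tert-butyldimethylsilyl)oxy]methyl}but-2-enoic acid | C/C=C(/CO[Si](C)(C)C(C)(C)C)C(=O)O | intermediate
18 | (2Z)-2-{[(tert-butyldimethylsilyl)oxy]methyl}but-2-enoic 2,4,6-trichlorobenzoic anhydride | C/C=C(/CO[Si](C)(C)C(C)(C)C)C(=O)OC(=O)c1c(Cl)cc(Cl)cc1Cl | intermediate (not isolated)
19 | (2R,3S)-3-(3,4-dimethoxyphenyl)-3-hydroxy-2-[(2E)-3-(4-methoxyphenyl)prop-2-en-1-yl]propyl (2Z)-2-{[(tert-butyldimethylsilyl)oxy]methyl}but-2-enoate | C/C=C(/CO[Si](C)(C)C(C)(C)C)C(=O)OC[C@@H](C/C=C/c1ccc(OC)cc1)[C@H](O)c1ccc(OC)c(OC)c1 | intermediate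
20 | (2R,3S)-3-(3,4-dimethoxyphenyl)-3-hydroxy-2-[(2E)-3-(4-methoxyphenyl)prop-2-en-1-yl]propyl (2Z)-2-(hydroxymethyl)but-2-enoate | C/C=C(/CO)C(=O)OC[C@@H](C/C=C/c1ccc(OC)cc1)[C@H](O)c1ccc(OC)c(OC)c1 | target

**Step count and risks**

Total steps: 14. Longest linear sequence: 10 (steps 1–8, 13, 14); the side-chain acid takes steps 9–12.

Steps most likely to fail:

1. Step 3. The carboxylate may add to the ipso carbon of the ring A radical cation (dearomatising spirolactonisation) in place of benzylic deprotonation, radical cations may couple aryl to aryl, the product may be oxidised further, and the closure may be poorly trans-selective. The fallback sets out from 1 and comes back at 6, replacing steps 1–4 by an auxiliary-controlled aldol route. (4S)-4-Benzyl-1,3-oxazolidin-2-one is N-acylated (n-BuLi, THF, −78 °C, then methyl 4-chloro-4-oxobutanoate) to methyl 4-[(4S)-4-benzyl-2-oxo-1,3-oxazolidin-3-yl]-4-oxobutanoate F1. Its Z boron enolate (n-Bu2BOTf, i-Pr2NEt, CH2Cl2, −78 °C) adds to 1 in an Evans syn aldol reaction to give methyl (3S)-4-[(4S)-4-benzyl-2-oxo-1,3-oxazolidin-3-yl]-3-[(S)-(3,4-dimethoxyphenyl)(hydroxy)methyl]-4-oxobutanoate F2. Acid-catalysed lactonisation (TsOH cat., CH2Cl2) with loss of methanol gives the trans lactone imide (4S)-4-benzyl-3-{[(2S,3S)-2-(3,4-dimethoxyphenyl)-5-oxooxolan-3-yl]carbonyl}-1,3-oxazolidin-2-one F3. Cleavage of the auxiliary with LiOH/H2O2 (THF/H2O, 0 °C) and acidification gives 6.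

2. Step 13. The Z enoate may isomerise to the more stable E isomer while the acyl group is activated, the secondary benzylic hydroxyl may be acylated as well, and the acyl group may migrate between the two hydroxyls. The fallback sets out from 12 and comes back at 19, and forms the ester by alkylation of the carboxylate so that the acyl carbon is never activated. Selective sulfonylation of the primary hydroxyl (TsCl, pyridine, CH2Cl2, 0 °C) gives (2R,3S)-3-(3,4-dimethoxyphenyl)-3-hydroxy-2-[(2E)-3-(4-methoxyphenyl)prop-2-en-1-yl]propyl 4-methylbenzenesulfonate F4. SN2 displacement by the caesium salt of 17 (Cs2CO3, DMF, 40 °C) gives 19.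

3. Step 7. The lactol may open too slowly for the weakly nucleophilic semi-stabilised ylide in the presence of two alkoxides, giving low conversion, and the alkene may form with poor geometric control. The fallback sets out from 8 and comes back at 12, replacing steps 7 and 8. Methylenation of the lactol (Ph3PCH3Br, KOtBu, THF, 0 °C → rt) gives (1S,2R)-1-(3,4-dimethoxyphenyl)-2-(prop-2-en-1-yl)propane-1,3-diol F5. Olefin cross-metathesis with 1-ethenyl-4-methoxybenzene (second-generation Grubbs catalyst, RuCl2(=CHPh)(PCy3)(H2IMes), CH2Cl2, 40 °C) should give 12 directly as the E alkene.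

**Further compounds**

F1 | step 3 | methyl 4-[(4S)-4-benzyl-2-oxo-1,3-oxazolidin-3-yl]-4-oxobutanoate | COC(=O)CCC(=O)N1C(=O)OC[C@@H]1Cc1ccccc1
F2 | step 3 | methyl (3S)-4-[(4S)-4-benzyl-2-oxo-1,3-oxazolidin-3-yl]-3-[(S)-(3,4-dimethoxyphenyl)(hydroxy)methyl]-4-oxobutanoate | O=C(N1C(=O)OC[C@@H]1Cc1ccccc1)[C@@H](CC(=O)OC)[C@H](O)c1ccc(OC)c(OC)c1
F3 | step 3 | (4S)-4-benzyl-3-{[(2S,3S)-2-(3,4-dimethoxyphenyl)-5-oxooxolan-3-yl]carbonyl}-1,3-oxazolidin-2-one | O=C(N1C(=O)OC[C@@H]1Cc1ccccc1)[C@H]1CC(=O)O[C@@H]1c1ccc(OC)c(OC)c1
F4 | step 13 | (2R,3S)-3-(3,4-dimethoxyphenyl)-3-hydroxy-2-[(2E)-3-(4-methoxyphenyl)prop-2-en-1-yl]propyl 4-methylbenzenesulfonate | Cc1ccc(cc1)S(=O)(=O)OC[C@@H](C/C=C/c1ccc(OC)cc1)[C@H](O)c1ccc(OC)c(OC)c1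
F5 | step 7 | (1S,2R)-1-(3,4-dimethoxyphenyl)-2-(prop-2-en-1-yl)propane-1,3-diol | OC[C@@H](CC=C)[C@H](O)c1ccc(OC)c(OC)c1
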